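Start from the amber run and the green run: both bend over, so count what is left to climb and not what is made. Green is the flask asked about, followed so far.

the same everywhere: starting material 0.050 M

|  | reagent | protic impurity | temperature | remark | time |
|---|---|---|---|---|---|
| green | 0.25 M | 0.015 M | 60 °C | the very flask that is asked about, followed so far |  |
| amber | 0.25 M | 0.015 M | 45 °C | run made earlier |  |
| flask | 0.250 M | 0.0150 M | 60 °C |  | 8.0 min |

| green: time / min | green: target / % | amber: time / min | amber: target / % |
|---|---|---|---|
| 0.833 | 8 | 2.00 | 5 |
| 1.50 | 10 | 3.00 | 3 |
| 2.50 | 16 | 5.00 | 11 |
| 3.00 | 13 | 6.00 | 16 |
| 4.00 | 19 | 8.00 | 14 |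
| 5.00 | 19 | 10.0 | 17 |

(scatter of a reading: 1.5 percentage points)

- what is taken out of target is counted as made
- what was read earlier has a scatter of 1.5 percentage points, one standard deviation
- additions bring no volume worth counting

- south: at 8.0 min add reagent, 50.0% of the amount charged, then wait 2.5 min
- north: change nothing and wait 2.5 min more
- north-east: at 8.0 min take out 90% of the target then present, then wait 2.5 min
- north-west: at 8.0 min raise the temperature by 25 K, then wait 2.5 min

- target, in percent of the starting material first charged, at 8.0 min
- the remedy with the largest gain of target, or "none" below 2 percentage points (south / north / north-east / north-west / none)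
- target present, with what was taken out counted in, in percent of the starting material first charged, after north
- target present, with what was taken out counted in, in percent of the starting material first charged, after north-east

1. Define the gap: the fraction of the climb to the ceiling still left. Assume it decays exponentially. Its gap half-life is the time in which that fraction halves.

2. Smooth the scatter by pairing green readings. The last pair averages 19.0% at 4.50 min, the middle pair 14.5% at 2.75 min. Take the last pair as the ceiling, and the gap half-life is 1.32 min.

3. Object: that ceiling is too low. At 4.50 min this half-life still leaves 9.47% of the climb. So correct the ceiling to 21.0%, and the gap half-life becomes 1.62 min. Stop here, because the readings scatter by 1.5 percentage points.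

4. Object again: does amber share this ceiling? Its middle pair gives a gap half-life of 3.70 min. That predicts 17.8% at 10.0 min, and amber reads 17%. So this last amber reading does not speak against the ceiling, within the scatter.

5. Reckon green at 8.0 min: the gap is 3.29%, so target stands near 20.3%. Waiting 2.5 min more gives about 20.8%.

6. Object once more: c(reagent) is charged at 5.00 times c(starting material), yet the ceiling is far below complete conversion. These readings show target and nothing else, so leave the remedies unranked.

The forecast gives 20.5%, slightly above this reckoning, then 20.8% after north and 30% after north-east. It picks north-east, and it says that a ceiling that “barely moves with temperature looks like reversible equilibrium”.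

The flask gives 20.6%, 21.0% after north and 26.3% after north-east. But the best remedy is north-west, with a gain of 16 points against 5.6 points for north-east. At 8.00 min, 40.2% of the starting material is still free in the flask. The gap measures the climb of target and not that stock. Used on waiting, the gap half-life predicts a gain of 0.45 points, and north gives 0.33 points.

    reagent + other conformer → isomer of the product A (k = 0.00300 /M/s, Ea = 59.0 kJ/mol)
    starting material + reagent → target (k = 0.00800 /M/s, Ea = 70.0 kJ/mol)
    2 reagent → homo dimer (k = 0.00710 /M/s, Ea = 51.0 kJ/mol)
    starting material + protic impurity → quenched substrate (k = 0.0680 /M/s, Ea = 65.0 kJ/mol)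
    starting material ⇌ other conformer (K = 0.130, k = 7.60 × 10⁻⁴ /s, Ea = 111 kJ/mol, ΔH = −10.0 kJ/mol)
    target ⇌ isomer of the product B (K = 1.20, k = 0.00270 /s, Ea = 83.0 kJ/mol, ΔH = −52.0 kJ/mol)
    (constants at 60 °C)

Now take the neighbour flask kept at 45 °C, with amber's gap half-life. The gap at 8.0 min is 22.3%, so target should stand near 16.3%. The computed result is 15.1%.

(All runs come from a simulation for substances that don't exist; scatter was added.)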